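I decided to reckon side product B and let side product A be the remainder, because the half-life of substrate by step 3 alone, 0.14 h, is far shorter than the 40 h of the run.

substrate 0.10 M (fed, over 30 min); gas phase 61 mM (held); time 40 h
    gas phase ⇌ dissolved gas, rate k1*(csat - [dissolved gas]) (k1 = 0.12 /min, csat = 61 mM)
    substrate + dissolved gas ⇌ target (K2 = 14 /M, k2 = 14 /M/min)
    substrate → side product A (k3 = 0.080 /min)
    substrate + target → side product B (k4 = 0.32 /M/min)
- percentages count the substrate that a species holds: one side product B counts as two
- at the start none of the gas is dissolved
- the reaction counts as stopped when no species that holds the substrate changes by six tenths of a point or more over the second half of the time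
- run time (flask): 40 h
- the state of affairs at 40 h: stopped, and by what, or still going (all of the substrate has reacted / forward and back rates have come level / it is still moving)
- part of the substrate gone at 40 h
- the side product A standing at 40 h, as a percentage of the substrate charged

Step 2 relaxes in 0.539 min, faster than the 12.5 min of step 3, and the dissolved gas fills in 8.33 min, less than the dosing time 30 min. So I held the gas at saturation, 61 mM, and the target at G = K2·csat = 0.854 times the substrate. Substrate and target then form one pool, drained by step 3 with the time τ = (1+G)/k3 = 23.2 min. The bench rule says a dosed material on a first-order drain stands at feed rate times drain time, here 0.0773 M. That rule needs a feed long against τ, but tf/τ is 1.29, so I took the pool to peak lower, near 0.0561 M.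

Step 4 runs at k4 times substrate times target, and step 3 at k3 times substrate. I replaced the target curve by its mean P, weighted by what passes through. An exponential fall has a weighted mean of half its height, which gave P = 0.0129 M. Then m = 2·k4·P/k3 = 0.103, a selectivity factor: the substrate lost to side product B per substrate reaching side product A. That put side product A at 90.7%. A triangular curve has a mean 1.33 times higher and gives 87.9%, so that was my error band, with a conversion of 100%.

The forecast said all of the substrate has reacted, 100% gone and side product A 93%, higher than the top of my band, on the ground that “Side product B competes only while the substrate and target are both concentrated”.

The flask gave all of the substrate has reacted, 100% gone and side product A 91.0% at 40.0 h. Backward turnover in step 2 stood at 99.5% of the forward one. The reading of m in this flask, side product B over side product A, is 0.0992, against my 0.103.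

For the neighbour flask with 0.025 M of substrate, my reckoned peak scales with the charge, so m becomes 0.0258 and side product B 2.52%. That flask gave side product B 2.65% and side product A 97.3%.

The constants used here belong to no real substance; the run is a simulation.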